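## Retrosynthetic overview
- Target **3** is an achiral 2,3-dihydroxybenzoate ester of a primary, iso-branched C18 alcohol. The SMILES has a CH(CH3)2 terminus and 15 CH2 groups, so the alkyl group is 16-methylheptadecyl. There are no stereocenters and no rings to build, because the catechol ring is already present in the starting material.
- The only disconnection is the ester C(acyl)–O bond, which gives 2,3-dihydroxybenzoic acid (**1**) and 16-methylheptadecan-1-ol (**2**).
- Phenols do not esterify under acid-catalysed Fischer conditions, so no protecting groups are needed.
- Assumption: **2** is purchasable as the pure iso-C18 alcohol (isostearyl alcohol, 16-methylheptadecan-1-ol). If it is not, it can be made by LiAlH4 reduction of the commercial acid (see fallbacks).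

## Route

**Step 1**
Reactants: **1** 2,3-dihydroxybenzoic acid (1.5 equiv); **2** 16-methylheptadecan-1-ol (1.0 equiv)
Product: **3** 16-methylheptadecyl 2,3-dihydroxybenzoate (Gentiside D)
Conditions: p-TsOH·H2O (10 mol%), toluene, reflux with Dean–Stark trap, N2, 16 h. Then wash with aq. NaHCO3 and purify on silica (hexanes/EtOAc).
Reagents that add atoms: none (p-TsOH is a catalyst and the excess acid is removed in the wash)
Why: This is a Fischer esterification in which the primary alcohol attacks the protonated carboxylic acid and azeotropic removal of water drives the equilibrium. The phenolic OH groups are poor nucleophiles and are not acylated under acid catalysis, and the intramolecular H-bond of the salicylate stabilises the product. No stereocenter is created, and the alkyl chain has none.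

## Checks
- **Structure:** The product has a 1,2,3-trisubstituted benzene with CO2R at C1 and OH at C2 and C3 (SMILES c1cccc(O)c1O), matching the target. The ester oxygen carries –(CH2)15–CH(CH3)2, matching the target chain.
- **Atom balance:** C7H6O4 (**1**) + C18H38O (**2**) − H2O = C25H42O4, which is the formula of **3**.
- **Functional group survival:** The catechol is kept under N2 and in acid, which limits oxidation to the quinone. The alkyl chain is inert. The NaHCO3 wash removes unreacted **1** (a carboxylic acid) but not the product, whose phenol pKa is about 10.
- **Stereochemistry:** The target has no stereocenters. The isopropyl CH bears two identical methyls, so it is not stereogenic.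

## Compound list
| No. | Name | SMILES | Role |
|---|---|---|---|
| 1 | 2,3-Dihydroxybenzoic acid | OC(=O)c1cccc(O)c1O | starting material |
| 2 | 16-Methylheptadecan-1-ol (iso-C18 alcohol) | CC(C)CCCCCCCCCCCCCCCO | starting material |
| 3 | 16-Methylheptadecyl 2,3-dihydroxybenzoate (Gentiside D) | CC(C)CCCCCCCCCCCCCCCOC(=O)c1cccc(O)c1O | target |

## Totals
- Total steps: 1
- Longest linear sequence: 1

## Three most likely failure points
There is only one step, so the three risks below are all within it.

1. **Low conversion in the Fischer esterification.** The acid is poorly soluble in toluene, and a 2-hydroxy acid is hindered and H-bonded. It may also partly decarboxylate to catechol at reflux.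
   - Fallback: use a protected route. Make 2,3-bis(benzyloxy)benzoic acid, couple it with **2** by Steglich esterification (EDC, DMAP, CH2Cl2), then remove the benzyl groups by H2, Pd/C.
2. **Catechol oxidation or streaking during work-up and chromatography.** This lowers the isolated yield.
   - Fallback: transesterify methyl 2,3-dihydroxybenzoate with **2** (Ti(OiPr)4, neat or in xylene, with distillative removal of MeOH). This avoids free carboxylic acid and the acidic medium, and the product can be purified by crystallisation or silica treated with 1% AcOH.
3. **Supply or purity of alcohol 2.** Commercial "isostearyl alcohol" is often a mixture of branched isomers, which would give an impure ester.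
   - Fallback: prepare **2** from commercial pure 16-methylheptadecanoic acid by LiAlH4 reduction in THF (0 °C to rt). This adds one step, giving a two-step route.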